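**Assumption:** the SMILES is taken literally: free hydrogen sulfate, (S) at the methyl-bearing carbon, (E) trisubstituted olefin, and the exocyclic olefin with the side chain cis to C4 (5E, the less stable geometry). Butenolide numbering is O1, C2(=O), C3(Me), C4(O), C5; the side chain runs C1′, C2′ and so on.

## Retrosynthetic overview
1. The sulfate goes on last (SO3·pyridine) onto the (5E)-tetronic acid, which is released from its 4-O-(2-trimethylsilylethyl) (TMSE) ether with fluoride.
2. The exocyclic C5=C1′ olefin comes from a stereospecific anti-dehydration of a 5,1′-erythro aldol. The C5–C1′ bond is the key intermolecular aldol between a lithiated 3-methyltetronate and the (S)-α-methyl C20 aldehyde.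
3. The aldehyde comes from a Negishi sp3–sp2 coupling (chain to furan C4) and a B-alkyl Suzuki coupling. The Suzuki partners are a Roche-ester-derived alkene and the (E)-vinyl iodide from carboalumination of pent-4-yn-1-ol.
4. The bisfuran bromide comes from furan-3-yllithium plus 4-bromofurfural, then ionic deoxygenation.
5. Both furans are bought intact. The only ring built is the butenolide (3-methyltetronic acid from ethyl 2-methylacetoacetate), closed before the aldol.

## Route

**Step 1**
Reactants: 1 3-bromofuran; 2 4-bromofuran-2-carbaldehyde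
Product: 4 (4-bromofuran-2-yl)(furan-3-yl)methanol (racemic), via furan-3-yllithium 3 (not isolated)
Conditions: 1, n-BuLi (1.05 equiv), THF, −78 °C, 30 min; then 2, −78 °C, 1 h; H2O
Reagents that add atoms: none
Why: Bromine–lithium exchange then 1,2-addition; at −78 °C furan-3-yllithium is positionally stable and adds to the aldehyde much faster than it exchanges with the ring bromide, and the racemic carbinol centre is erased in step 2.

**Step 2**
Reactants: 4 (4-bromofuran-2-yl)(furan-3-yl)methanol
Product: 5 4-bromo-2-(furan-3-ylmethyl)furan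
Conditions: Et3SiH (5 equiv), TFA (3 equiv), CH2Cl2, −20 → 0 °C, slow inverse addition of dilute 4
Reagents that add atoms: none
Why: Ionic hydrogenation (Kursanov–Parnes); the doubly furyl-stabilised cation forms readily and is captured by the large excess of silane before it can alkylate another furan, and the C–Br bond is inert.

**Step 3**
Reactants: 6 methyl (2R)-3-hydroxy-2-methylpropanoate ((R)-Roche ester)
Product: 7 methyl (2R)-3-[(tert-butyldiphenylsilyl)oxy]-2-methylpropanoate
Conditions: TBDPSCl, imidazole, DMF, 0 °C → rt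
Reagents that add atoms: tert-butyl(chloro)diphenylsilane, CC(C)(C)[Si](Cl)(c1ccccc1)c1ccccc1
Why: Standard silylation of a primary alcohol; TBDPS survives every step up to step 11, and the chiral-pool centre becomes C2′ of the target.

**Step 4**
Reactants: 7 silyl ether ester
Product: 8 (2S)-3-[(tert-butyldiphenylsilyl)oxy]-2-methylpropan-1-ol
Conditions: DIBAL-H (2.3 equiv), CH2Cl2, −78 → 0 °C; Rochelle salt
Reagents that add atoms: none
Why: Full hydride reduction of the ester avoids the over- and under-reduction of a direct ester-to-aldehyde stop; the stereocentre is untouched and the descriptor changes only through CIP ranking.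

**Step 5**
Reactants: 8 mono-protected diol
Product: 9 (2R)-3-[(tert-butyldiphenylsilyl)oxy]-2-methylpropanal
Conditions: Dess–Martin periodinane (1.2 equiv), CH2Cl2, 0 °C → rt; used at once
Reagents that add atoms: none
Why: Dess–Martin oxidation is non-basic and fast, so the α-stereocentre does not epimerise.

**Step 6**
Reactants: 9 aldehyde
Product: 10 tert-butyl{[(2S)-2-methylbut-3-en-1-yl]oxy}diphenylsilane
Conditions: Ph3PCH3Br (1.5 equiv), n-BuLi (1.4 equiv), THF, 0 °C; then 9, −78 °C → rt
Reagents that add atoms: methyltriphenylphosphonium bromide, C[P+](c1ccccc1)(c1ccccc1)c1ccccc1.[Br-]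
Why: Wittig methylenation; the unstabilised ylide adds at low temperature faster than it enolises the aldehyde, so configuration is retained.

**Step 7**
Reactants: 11 pent-4-yn-1-ol
Product: 13 (4E)-5-iodo-4-methylpent-4-en-1-ol, via (E)-alkenylalane 12 (not isolated)
Conditions: Me3Al (3 equiv), Cp2ZrCl2 (0.25 equiv), CH2Cl2, 0 °C → rt, 16 h; I2, THF, −30 °C; aqueous work-up
Reagents that add atoms: trimethylaluminium, C[Al](C)C; iodine, II
Why: Negishi Zr-catalysed carboalumination adds Me and Al syn with the methyl on the internal carbon, and iodinolysis proceeds with retention, which fixes the (E) trisubstituted olefin.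

**Step 8**
Reactants: 10 terminal alkene; 13 vinyl iodide
Product: 15 (4E,8S)-9-[(tert-butyldiphenylsilyl)oxy]-4,8-dimethylnon-4-en-1-ol, via B-alkyl-9-BBN 14 (not isolated)
Conditions: 10, 9-BBN (1.3 equiv), THF, rt, 4 h; then 13, PdCl2(dppf) (5 mol %), AsPh3 (10 mol %), Cs2CO3, DMF–H2O, rt
Reagents that add atoms: none
Why: Anti-Markovnikov hydroboration followed by B-alkyl Suzuki–Miyaura coupling; the vinyl iodide couples with retention of geometry, the free hydroxyl is tolerated, and the stereocentre is remote from the reacting carbon.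

**Step 9**
Reactants: 15 alcohol
Product: 16 tert-butyl{[(2S,5E)-9-iodo-2,6-dimethylnon-5-en-1-yl]oxy}diphenylsilane
Conditions: I2, PPh3, imidazole, CH2Cl2, 0 °C
Reagents that add atoms: iodine, II
Why: Appel (Garegg–Samuelsson) iodination of an unhindered primary alcohol; olefin and silyl ether are inert.

**Step 10**
Reactants: 16 alkyl iodide; 5 4-bromo-2-(furan-3-ylmethyl)furan
Product: 18 tert-butyl({(2S,5E)-9-[5-(furan-3-ylmethyl)furan-3-yl]-2,6-dimethylnon-5-en-1-yl}oxy)diphenylsilane, via alkylzinc iodide 17 (not isolated)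
Conditions: 16, activated Zn dust, LiCl, THF, 40 °C; then 5, Pd(OAc)2 (2 mol %), SPhos (4 mol %), THF, rt → 45 °C
Reagents that add atoms: none
Why: Negishi sp3–sp2 coupling; primary alkylzinc halides form cleanly (a pent-4-enyl radical has no favourable cyclisation) and couple with heteroaryl bromides under Pd/SPhos without β-hydride problems or attack on the furans.

**Step 11**
Reactants: 18 silyl ether
Product: 19 (2S,5E)-9-[5-(furan-3-ylmethyl)furan-3-yl]-2,6-dimethylnon-5-en-1-ol
Conditions: TBAF (1.5 equiv), THF, rt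
Reagents that add atoms: none
Why: Fluoride desilylation is neutral to furans and olefin, unlike acidic or oxidative deprotections.

**Step 12**
Reactants: 19 alcohol
Product: 20 (2S,5E)-9-[5-(furan-3-ylmethyl)furan-3-yl]-2,6-dimethylnon-5-enal
Conditions: Dess–Martin periodinane (1.2 equiv), NaHCO3, CH2Cl2, 0 °C → rt; short silica plug, used at once
Reagents that add atoms: none
Why: Buffered Dess–Martin oxidation spares the acid-sensitive furans and does not epimerise the α-methyl centre.

**Step 13**
Reactants: 21 ethyl 2-methyl-3-oxobutanoate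
Product: 23 4-hydroxy-3-methylfuran-2(5H)-one (3-methyltetronic acid), via ethyl 4-bromo-2-methyl-3-oxobutanoate 22 (not isolated)
Conditions: Br2 (1.0 equiv), CHCl3, 0 °C → rt, 16 h; concentrate; neat, 110 °C, 3 h; crystallise from EtOAc
Reagents that add atoms: none
Why: The classical tetronic acid synthesis; HBr equilibrates the kinetic α-bromide to the γ-bromide, which lactonises thermally with loss of bromoethane.

**Step 14**
Reactants: 23 3-methyltetronic acid
Product: 24 3-methyl-4-[2-(trimethylsilyl)ethoxy]furan-2(5H)-one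
Conditions: 2-(trimethylsilyl)ethanol, PPh3, DIAD, THF, 0 °C → rt
Reagents that add atoms: 2-(trimethylsilyl)ethanol, C[Si](C)(C)CCO
Why: Mitsunobu alkylation of the acidic enol (pKa about 4) goes on O4 only and avoids the C3-alkylation seen with alkyl halides; TMSE is chosen because it leaves later under non-nucleophilic, non-acidic conditions.

**Step 15 (key step)**
Reactants: 24 TMSE tetronate; 20 aldehyde
Product: 26 (5R)-5-{(1R,2S,5E)-9-[5-(furan-3-ylmethyl)furan-3-yl]-1-hydroxy-2,6-dimethylnon-5-en-1-yl}-3-methyl-4-[2-(trimethylsilyl)ethoxy]furan-2(5H)-one, via lithium furanolate 25 (not isolated)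
Conditions: 24 (1.3 equiv), LDA (commercial, 1.35 equiv), THF, −78 °C, 45 min; 20, −78 °C, 1 h; AcOH quench at −78 °C; chromatographic erythro/threo separation
Reagents that add atoms: none
Why: Intermolecular aldol addition; LDA removes the only acidic proton (C5–H) to give the aromatic 2-furanolate, which adds through C5 faster than it enolises the aldehyde, so C2′ stays (S); the open transition state gives roughly equal erythro and threo adducts, so the 5,1′-erythro (like) Felkin isomer 26 is secured by chromatography rather than by selectivity (its anti-Felkin erythro partner may be carried along because it gives the same olefin).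

**Step 16**
Reactants: 26 erythro aldol
Product: 27 (5E)-5-{(2S,5E)-9-[5-(furan-3-ylmethyl)furan-3-yl]-2,6-dimethylnon-5-en-1-ylidene}-3-methyl-4-[2-(trimethylsilyl)ethoxy]furan-2(5H)-one
Conditions: PPh3 (3.3 equiv) and DIAD (3.0 equiv) premixed, THF, −30 °C; then 26, −30 °C → rt, dark; rapid chromatography
Reagents that add atoms: none
Why: Mitsunobu-type dehydration; the alkoxyphosphonium group leaves in a concerted anti-periplanar E2 with C5–H under near-neutral conditions, so the like-configured (5R,1′R) adduct must place C2′ cis to C4 and gives the (5E) olefin, whereas base-mediated E1cB methods funnel to Z; premixing leaves no free azodicarboxylate to attack the furans, and C2′ is untouched.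

**Step 17**
Reactants: 27 (5E)-TMSE tetronate
Product: 28 (5E)-5-{(2S,5E)-9-[5-(furan-3-ylmethyl)furan-3-yl]-2,6-dimethylnon-5-en-1-ylidene}-4-hydroxy-3-methylfuran-2(5H)-one
Conditions: TBAF·3H2O (1.5 equiv), THF, 0 °C, 30 min, dark; cold 0.1 M HCl to pH 3, EtOAc; used at once
Reagents that add atoms: none
Why: Fluoride-triggered β-silyl fragmentation releases ethene and the delocalised tetronate anion; there is no thiolate, amine or strong acid that could add reversibly to C1′, so the E geometry and C2′ are preserved.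

**Step 18**
Reactants: 28 (5E)-tetronic acid
Product: 30 (2E)-2-{(2S,5E)-9-[5-(furan-3-ylmethyl)furan-3-yl]-2,6-dimethylnon-5-en-1-ylidene}-4-methyl-5-oxo-2,5-dihydrofuran-3-yl hydrogen sulfate (target), via pyridinium sulfate salt 29 (not isolated)
Conditions: SO3·pyridine (3 equiv), DMF, 0 °C → rt, 2 h, dark; then Dowex 50W (H+ form), MeOH–H2O, 0 °C; C18 desalting, lyophilise cold
Reagents that add atoms: sulfur trioxide–pyridine complex, [O-]S(=O)(=O)[n+]1ccccc1
Why: O-sulfation of the acidic enol with a mild SO3 donor occurs at O4, the only hydroxyl present, and brief cold proton exchange gives the hydrogen sulfate without prolonged acid contact for the furans.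

## Compound list
1 | 3-bromofuran | Brc1ccoc1 | starting material
2 | 4-bromofuran-2-carbaldehyde | O=Cc1cc(Br)co1 | starting material
3 | furan-3-yllithium | [Li]c1ccoc1 | intermediate
4 | (4-bromofuran-2-yl)(furan-3-yl)methanol (racemic) | OC(c1ccoc1)c1cc(Br)co1 | intermediate
5 | 4-bromo-2-(furan-3-ylmethyl)furan | Brc1coc(Cc2ccoc2)c1 | intermediate
6 | methyl (2R)-3-hydroxy-2-methylpropanoate | OC[C@@H](C)C(=O)OC | starting material
7 | methyl (2R)-3-[(tert-butyldiphenylsilyl)oxy]-2-methylpropanoate | CC(C)(C)[Si](c1ccccc1)(c1ccccc1)OC[C@@H](C)C(=O)OC | intermediate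
8 | (2S)-3-[(tert-butyldiphenylsilyl)oxy]-2-methylpropan-1-ol | CC(C)(C)[Si](c1ccccc1)(c1ccccc1)OC[C@@H](C)CO | intermediate
9 | (2R)-3-[(tert-butyldiphenylsilyl)oxy]-2-methylpropanal | CC(C)(C)[Si](c1ccccc1)(c1ccccc1)OC[C@@H](C)C=O | intermediate
10 | tert-butyl{[(2S)-2-methylbut-3-en-1-yl]oxy}diphenylsilane | CC(C)(C)[Si](c1ccccc1)(c1ccccc1)OC[C@@H](C)C=C | intermediate
11 | pent-4-yn-1-ol | C#CCCCO | starting material
12 | [(1E)-5-(dimethylalumanyloxy)-2-methylpent-1-en-1-yl]dimethylalumane | C[Al](C)/C=C(\C)CCCO[Al](C)C | intermediate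
13 | (4E)-5-iodo-4-methylpent-4-en-1-ol | I/C=C(\C)CCCO | intermediate
14 | 9-{(3S)-4-[(tert-butyldiphenylsilyl)oxy]-3-methylbutyl}-9-borabicyclo[3.3.1]nonane | CC(C)(C)[Si](c1ccccc1)(c1ccccc1)OC[C@@H](C)CCB1C2CCCC1CCC2 | intermediate
15 | (4E,8S)-9-[(tert-butyldiphenylsilyl)oxy]-4,8-dimethylnon-4-en-1-ol | CC(C)(C)[Si](c1ccccc1)(c1ccccc1)OC[C@@H](C)CC/C=C(\C)CCCO | intermediate
16 | tert-butyl{[(2S,5E)-9-iodo-2,6-dimethylnon-5-en-1-yl]oxy}diphenylsilane | CC(C)(C)[Si](c1ccccc1)(c1ccccc1)OC[C@@H](C)CC/C=C(\C)CCCI | intermediate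
17 | {(4E,8S)-9-[(tert-butyldiphenylsilyl)oxy]-4,8-dimethylnon-4-en-1-yl}zinc iodide | CC(C)(C)[Si](c1ccccc1)(c1ccccc1)OC[C@@H](C)CC/C=C(\C)CCC[Zn]I | intermediate
18 | tert-butyl({(2S,5E)-9-[5-(furan-3-ylmethyl)furan-3-yl]-2,6-dimethylnon-5-en-1-yl}oxy)diphenylsilane | CC(C)(C)[Si](c1ccccc1)(c1ccccc1)OC[C@@H](C)CC/C=C(\C)CCCc1coc(Cc2ccoc2)c1 | intermediate
19 | (2S,5E)-9-[5-(furan-3-ylmethyl)furan-3-yl]-2,6-dimethylnon-5-en-1-ol | OC[C@@H](C)CC/C=C(\C)CCCc1coc(Cc2ccoc2)c1 | intermediate
20 | (2S,5E)-9-[5-(furan-3-ylmethyl)furan-3-yl]-2,6-dimethylnon-5-enal | O=C[C@@H](C)CC/C=C(\C)CCCc1coc(Cc2ccoc2)c1 | intermediate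
21 | ethyl 2-methyl-3-oxobutanoate | CCOC(=O)C(C)C(C)=O | starting material
22 | ethyl 4-bromo-2-methyl-3-oxobutanoate (racemic) | CCOC(=O)C(C)C(=O)CBr | intermediate
23 | 4-hydroxy-3-methylfuran-2(5H)-one | CC1=C(O)COC1=O | intermediate
24 | 3-methyl-4-[2-(trimethylsilyl)ethoxy]furan-2(5H)-one | CC1=C(OCC[Si](C)(C)C)COC1=O | intermediate
25 | lithium 3-methyl-4-[2-(trimethylsilyl)ethoxy]furan-2-olate | [Li+].[O-]c1occ(OCC[Si](C)(C)C)c1C | intermediate
26 | (5R,1′R,2′S,5′E) erythro aldol adduct | CC1=C(OCC[Si](C)(C)C)[C@@H]([C@H](O)[C@@H](C)CC/C=C(\C)CCCc2coc(Cc3ccoc3)c2)OC1=O | intermediate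
27 | (5E,2′S,5′E)-5-alkylidene TMSE tetronate | CC1=C(OCC[Si](C)(C)C)/C(=C\[C@@H](C)CC/C=C(\C)CCCc2coc(Cc3ccoc3)c2)OC1=O | intermediate
28 | (5E,2′S,5′E)-5-alkylidene-4-hydroxy-3-methylfuran-2(5H)-one | CC1=C(O)/C(=C\[C@@H](C)CC/C=C(\C)CCCc2coc(Cc3ccoc3)c2)OC1=O | intermediate
29 | pyridinium salt of the target sulfate | CC1=C(OS(=O)(=O)[O-])/C(=C\[C@@H](C)CC/C=C(\C)CCCc2coc(Cc3ccoc3)c2)OC1=O.c1cc[nH+]cc1 | intermediate
30 | CNP0018233.1, hydrogen sulfate | CC1=C(OS(=O)(=O)O)/C(=C\[C@@H](C)CC/C=C(\C)CCCc2coc(Cc3ccoc3)c2)OC1=O | target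

## Step count and risks
Total steps: 18. Longest linear sequence: 13 steps (6 → 7 → 8 → 9 → 10 → 15 → 16 → 18 → 19 → 20 → 26 → 27 → 28 → 30).

**Risk 1, step 16 (with the unselective step 15).** The anti-E2 has to build the geometry that pushes the sec-alkyl group against the 4-alkoxy group, and an E1cB leak would give Z. The fallback sets out from 26 and comes back at 27; the threo fractions set aside in step 15 can be fed in as well. Mesylation (MsCl, Et3N, CH2Cl2, 0 °C) gives the 1′-methanesulfonate of the aldol adduct F2. DBU then gives, by stereoconvergent E1cB, the thermodynamic (5Z)-alkylidene TMSE tetronate F3. Irradiation of F3 (350 nm, Pyrex, rigorously degassed MeCN so that no singlet oxygen reaches the furans) sets up an E/Z photostationary mixture. 27 is separated from it by chromatography or HPLC, and the recovered Z isomer is irradiated again.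

**Risk 2, step 18.** The enol sulfate is a vinylogous mixed anhydride, the free acid form is harsh on the furans, and any Z contaminant cannot be removed from a salt. The fallback sets out from 28 and comes back at 30. Treatment with 2,2,2-trichloroethyl chlorosulfate and Et3N (THF, 0 °C) gives the neutral 2,2,2-trichloroethyl sulfate diester of the tetronic acid F4, which can be purified on silica and freed of Z isomer. Reductive fragmentation with Zn dust and HCO2NH4 (THF–MeOH, rt) gives the ammonium salt of the target sulfate F5. The same cold H+ exchange then delivers 30.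

**Risk 3, step 2.** The difuryl cation can alkylate furan rings and oligomerise. The fallback sets out from 2 and comes back at 5. Condensation with tosylhydrazide (MeOH, rt) gives 4-bromofuran-2-carbaldehyde N-tosylhydrazone F1. Heating F1 with furan-3-ylboronic acid and K2CO3 in dioxane at 110 °C is a metal-free reductive coupling: diazo formation, boronate 1,2-shift, then protodeboronation. It builds the CH2 bridge directly, without a carbocation and without Pd, so the C–Br bond survives.

## Further compounds
F1 | step 2 | 4-bromofuran-2-carbaldehyde N-tosylhydrazone | Cc1ccc(cc1)S(=O)(=O)N/N=C/c1cc(Br)co1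
F2 | step 16 | 1′-methanesulfonate of the aldol adduct | CC1=C(OCC[Si](C)(C)C)[C@@H]([C@H](OS(C)(=O)=O)[C@@H](C)CC/C=C(\C)CCCc2coc(Cc3ccoc3)c2)OC1=O
F3 | step 16 | (5Z)-alkylidene TMSE tetronate | CC1=C(OCC[Si](C)(C)C)/C(=C/[C@@H](C)CC/C=C(\C)CCCc2coc(Cc3ccoc3)c2)OC1=O
F4 | step 18 | 2,2,2-trichloroethyl sulfate diester of the tetronic acid | CC1=C(OS(=O)(=O)OCC(Cl)(Cl)Cl)/C(=C\[C@@H](C)CC/C=C(\C)CCCc2coc(Cc3ccoc3)c2)OC1=O
F5 | step 18 | ammonium salt of the target sulfate | CC1=C(OS(=O)(=O)[O-])/C(=C\[C@@H](C)CC/C=C(\C)CCCc2coc(Cc3ccoc3)c2)OC1=O.[NH4+]
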